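**Retrosynthetic overview**
- The target is a cyclohex-2-en-1-one ring (C1=O, C2=C3) with an unbranched C19 chain on C3. The chain is cut at its C11–C12 CH2–CH2 bond (C12 lies eight CH2 groups from ring C3), and each end is traced back to a CO2H group: dodecanoic acid and 9-(3-oxocyclohex-1-en-1-yl)nonanoic acid. These are joined in the last step by a crossed Kolbe anodic decarboxylative radical coupling.
- Enabling feature: C11 and C12 are unsubstituted methylenes inside a polymethylene chain, so both cut ends are primary, non-stabilised radicals that dimerise instead of over-oxidising. The only functional group, the ring enone O=C1–C2=C3, is electron-poor, has a fully substituted β-carbon (C3) and is too far away to trap the radical (only a ring of nine or more atoms could form).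
- The enone acid comes from a B-alkyl Suzuki–Miyaura coupling at ring C3 (3-bromocyclohex-2-en-1-one with the 9-BBN adduct of methyl non-8-enoate), followed by saponification.
- Rings: the single carbocycle is bought intact as cyclohexane-1,3-dione; no ring is formed in the route.

Key step: step 4

Remark on the chemistry: the target has no stereocentre and no stereogenic double bond, so the main route needs no stereocontrol and all its SMILES are written without stereodescriptors.

**Step 1**
Reactants: 1 cyclohexane-1,3-dione
Product: 2 3-bromocyclohex-2-en-1-one
Conditions: (COBr)2 (1.2 equiv), DMF (cat.), CH2Cl2, 0 °C → rt; used promptly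
Reagents that add atoms: oxalyl bromide, O=C(Br)C(=O)Br
Why: Vilsmeier-type activation of the enol oxygen of the 1,3-dione followed by bromide addition–elimination at C3 should give the β-bromo enone (halodehydroxylation of a vinylogous acid), with CO, CO2 and HBr as the only co-products.

**Step 2**
Reactants: 3 methyl non-8-enoate, 2 3-bromocyclohex-2-en-1-one
Product: 5 methyl 9-(3-oxocyclohex-1-en-1-yl)nonanoate, via B-alkyl-9-BBN adduct 4 (not isolated)
Conditions: 3, 9-BBN (1.1 equiv), THF, 0 °C → rt; then 2, PdCl2(dppf)·CH2Cl2 (3 mol%), K3PO4 (3 equiv, 3 M aq), DMF/THF, rt → 50 °C
Reagents that add atoms: none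
Why: Anti-Markovnikov hydroboration of the terminal alkene (the ester is inert to 9-BBN at rt) followed by B-alkyl Suzuki–Miyaura coupling with the activated vinylic C3–Br bond should give the ester, because dppf favours reductive elimination over β-hydride elimination and K3PO4 is mild enough for the methyl ester.

**Step 3**
Reactants: 5 methyl 9-(3-oxocyclohex-1-en-1-yl)nonanoate
Product: 6 9-(3-oxocyclohex-1-en-1-yl)nonanoic acid
Conditions: LiOH·H2O (2 equiv), THF/H2O 3:1, 0 °C → rt; then 1 M HCl to pH 3
Reagents that add atoms: lithium hydroxide, [Li+].[OH-]
Why: Saponification (BAc2) of the unhindered methyl ester should be much faster at or below rt than any base-mediated reaction of the β,β-disubstituted enone, to which hydroxide adds only reversibly.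

**Step 4**
Reactants: 6 9-(3-oxocyclohex-1-en-1-yl)nonanoic acid, 7 dodecanoic acid (lauric acid)
Product: 8 3-nonadecylcyclohex-2-en-1-one
Conditions: 6 (1 equiv), 7 (6 equiv), KOH (5–8 mol% per CO2H), MeOH, undivided cell, small smooth Pt anode (ca. 0.3 A cm−2), large-area Pt cathode, constant current, 45–50 °C, until the electrolyte turns faintly alkaline; extraction, SiO2 (hexane, then hexane/EtOAc)
Reagents that add atoms: none
Why: Mixed Kolbe electrolysis: the carboxylates of 6 and 7 are oxidised by one electron at the platinum anode at high current density, the acyloxy radicals lose CO2, and the primary undecyl and 8-(3-oxocyclohex-1-en-1-yl)octyl radicals combine in the concentrated radical layer at the electrode to form the C11–C12 bond, a union of two carbons of like polarity that both began as carboxyl-bearing termini, while the carboxyl protons leave as hydrogen at the cathode. The closest known reaction type is the crossed Kolbe coupling of a fatty acid with an ω-functionalised alkanoic acid (keto acids, half esters, unsaturated acids), the classical electrochemical entry to long-chain lipids and pheromones. No ring is closed and no stereocentre is formed. The step needs cross- over homo-coupling, which the six-fold excess of cheap 7 should secure statistically for the radicals derived from 6, while the co-formed homodimer docosane is a non-polar hydrocarbon that melts below the cell temperature (so it should not coat the anode) and is removed by chromatography. It also needs radical dimerisation instead of further oxidation to carbocations (Hofer–Moest products), which is secured by both radicals being unbranched, primary and free of α-heteroatoms, together with smooth Pt, weakly acidic methanol and high anodic current density. Finally the enone must survive: it is electron-poor and should not be oxidised at the anode, its β-carbon C3 is fully substituted and eight CH2 groups from the radical centre so that neither cyclisation nor intermolecular radical addition should compete, and at a large-area Pt cathode in the acidic medium proton reduction should take precedence over enone reduction.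

**Compound list**
1 | cyclohexane-1,3-dione | O=C1CCCC(=O)C1 | starting material
2 | 3-bromocyclohex-2-en-1-one | O=C1C=C(Br)CCC1 | intermediate
3 | methyl non-8-enoate | C=CCCCCCCC(=O)OC | starting material
4 | methyl 9-(9-borabicyclo[3.3.1]nonan-9-yl)nonanoate | COC(=O)CCCCCCCCB1C2CCCC1CCC2 | intermediate (not isolated)
5 | methyl 9-(3-oxocyclohex-1-en-1-yl)nonanoate | COC(=O)CCCCCCCCC1=CC(=O)CCC1 | intermediate
6 | 9-(3-oxocyclohex-1-en-1-yl)nonanoic acid | OC(=O)CCCCCCCCC1=CC(=O)CCC1 | intermediate
7 | dodecanoic acid (lauric acid) | CCCCCCCCCCCC(=O)O | starting material
8 | 3-nonadecylcyclohex-2-en-1-one | CCCCCCCCCCCCCCCCCCCC1=CC(=O)CCC1 | target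

**Step count and risks**
Total step count: 4. Longest linear sequence: 4 steps (1 → 2 → 5 → 6 → 8); the branch from 3 is 3 steps.

Steps most likely to fail, in order of risk:

1. Step 4. The electrolysis may suffer from poor cross- versus homo-coupling, fouling of the anode by waxy hydrocarbon, or electrochemical attack on the enone (cathodic reduction or radical addition). The fallback forms the same C11–C12 bond by a polar palladium cross-coupling; it sets out from 2 and comes back at 8. 8-Bromooct-1-ene is hydroborated with 9-BBN (THF, rt) to 9-(8-bromooctyl)-9-borabicyclo[3.3.1]nonane F1. F1 is coupled with 2 under the conditions of step 2 (only the vinylic C–Br bond should undergo oxidative addition with PdCl2(dppf)) to give 3-(8-bromooctyl)cyclohex-2-en-1-one F2. Undec-1-ene is hydroborated with 9-BBN to 9-undecyl-9-borabicyclo[3.3.1]nonane F3. F2 and F3 are then joined in a Pd(OAc)2/PCy3-catalysed alkyl–alkyl Suzuki–Miyaura coupling of the primary alkyl bromide (K3PO4·H2O, THF, rt), which should give 8.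

2. Step 2. Transmetalation of the B-alkyl group may be slow, with competing β-hydride elimination or protodeboronation, and the aqueous base may decompose the labile bromoenone or hydrolyse the ester early. The fallback is a base-free, anhydrous Negishi coupling; it sets out from 2 and comes back at 5. Zinc dust (LiCl, THF, 50 °C) is inserted into methyl 9-bromononanoate to give bromo(9-methoxy-9-oxononyl)zinc F4. F4 is coupled with 2 using Pd(PPh3)4 (THF, rt), which should give 5.

3. Step 3. During saponification the base may cause deconjugation of the enone or aldol/Michael self-condensation. The fallback makes the acid by oxidation under acidic conditions, with no ester and no hydroxide; it sets out from 1 and comes back at 6.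
   - 1 is converted (EtOH, cat. TsOH, toluene, Dean–Stark) into 3-ethoxycyclohex-2-en-1-one F5.
   - 9-Bromononan-1-ol is protected (3,4-dihydro-2H-pyran, PPTS, CH2Cl2) as racemic 2-[(9-bromononyl)oxy]oxane F6, which is turned (Mg, THF) into bromo[9-(oxan-2-yloxy)nonyl]magnesium F7.
   - 1,2-Addition of F7 to F5 should give 3-ethoxy-1-[9-(oxan-2-yloxy)nonyl]cyclohex-2-en-1-ol F8 as its bromomagnesium alkoxide (mixture of diastereomers, both centres lost in the next operation).
   - Aqueous HCl/THF at rt should hydrolyse the enol ether with allylic transposition (Stork–Danheiser sequence) and cleave the THP acetal in the same operation, giving 3-(9-hydroxynonyl)cyclohex-2-en-1-one F9.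
   - Jones oxidation (CrO3, H2SO4, acetone, 0 °C) of F9 should give 6.

**Further compounds**
F1 | step 4 | 9-(8-bromooctyl)-9-borabicyclo[3.3.1]nonane | BrCCCCCCCCB1C2CCCC1CCC2
F2 | step 4 | 3-(8-bromooctyl)cyclohex-2-en-1-one | BrCCCCCCCCC1=CC(=O)CCC1
F3 | step 4 | 9-undecyl-9-borabicyclo[3.3.1]nonane | CCCCCCCCCCCB1C2CCCC1CCC2
F4 | step 2 | bromo(9-methoxy-9-oxononyl)zinc | COC(=O)CCCCCCCC[Zn]Br
F5 | step 3 | 3-ethoxycyclohex-2-en-1-one | CCOC1=CC(=O)CCC1
F6 | step 3 | 2-[(9-bromononyl)oxy]oxane (racemic) | BrCCCCCCCCCOC1CCCCO1
F7 | step 3 | bromo[9-(oxan-2-yloxy)nonyl]magnesium (racemic) | Br[Mg]CCCCCCCCCOC1CCCCO1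
F8 | step 3 | 3-ethoxy-1-[9-(oxan-2-yloxy)nonyl]cyclohex-2-en-1-ol (diastereomer mixture, formed as bromomagnesium alkoxide) | CCOC1=CC(O)(CCCCCCCCCOC2CCCCO2)CCC1
F9 | step 3 | 3-(9-hydroxynonyl)cyclohex-2-en-1-one | OCCCCCCCCCC1=CC(=O)CCC1
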